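**Retrosynthetic overview**

- Feature: the pyranone ring (O1, C2, C3, C4, C4a, C8a) fused to ring A is read as the C8a phenol oxygen, a C4 carbonyl carbon from CO, and the C2(Ph)–C3 unit of phenylacetylene. The neighbouring C8 oxygen cannot take part in ring closure and becomes the butyrate site.
- Target 18 ⇐ hydrogenolysis of the 5-O-benzyl ether ⇐ C3 hydroxylation by C2=C3 epoxidation and rearrangement ⇐ 8-O-butyrylation of 8-hydroxyflavone 13.
- 13 ⇐ iodocatechol 8 + CO 10 + phenylacetylene 9, forming C4a–C4, C4–C3 and O1–C2. This is the only ring closed in the route; ring A and the 2-phenyl ring are bought.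
- 8 ⇐ acetal-directed ortho-lithiation and iodination of benzyl ether 5 ⇐ Baeyer–Villiger oxidation of bis-MOM aldehyde 2 ⇐ 5-hydroxyvanillin 1.

Key step: step 6

Remark: the target has no stereocentre and is achiral, so the single-enantiomer requirement is met by the constitution alone and no stereocontrol is needed.

**Route**

Step 1
Reactants: 1 5-hydroxyvanillin (3,4-dihydroxy-5-methoxybenzaldehyde)
Product: 2 3-methoxy-4,5-bis(methoxymethoxy)benzaldehyde
Conditions: MOMCl (2.6 equiv), i-Pr2NEt, CH2Cl2, 0 °C → rt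
Reagents that add atoms: chloromethyl methyl ether (MOMCl), COCCl
Why: Williamson-type O-alkylation (via the methoxymethyl oxocarbenium ion) should cap both catechol hydroxyls as acetals that later direct the lithiation, leaving the aldehyde untouched.

Step 2
Reactants: 2 3-methoxy-4,5-bis(methoxymethoxy)benzaldehyde
Product: 4 3-methoxy-4,5-bis(methoxymethoxy)phenol, via aryl formate 3 (not isolated)
Conditions: mCPBA, CH2Cl2, 0 °C → rt; aq. Na2SO3/NaHCO3 wash; then K2CO3 (cat.), MeOH, rt
Reagents that add atoms: meta-chloroperoxybenzoic acid (mCPBA), OOC(=O)c1cccc(Cl)c1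
Why: Baeyer–Villiger (Dakin-type) oxidation, in which the electron-rich aryl group with a para acetal oxygen should migrate in the Criegee adduct in preference to hydride, followed by methanolysis of the formate.

Step 3
Reactants: 4 3-methoxy-4,5-bis(methoxymethoxy)phenol
Product: 5 5-(benzyloxy)-1-methoxy-2,3-bis(methoxymethoxy)benzene
Conditions: BnBr, K2CO3, DMF, rt
Reagents that add atoms: benzyl bromide, BrCc1ccccc1
Why: Williamson ether synthesis on the only free phenol; the acetals are stable to base.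

Step 4
Reactants: 5 5-(benzyloxy)-1-methoxy-2,3-bis(methoxymethoxy)benzene
Product: 7 1-(benzyloxy)-2-iodo-5-methoxy-3,4-bis(methoxymethoxy)benzene, via aryllithium 6 (not isolated)
Conditions: n-BuLi, TMEDA, Et2O, 0 °C; then I2, THF, −78 °C → rt
Reagents that add atoms: iodine, II
Why: Directed ortho-metalation, in which the ring C–H between the benzyloxy group and the strongly coordinating methoxymethoxy group should be lithiated in preference to the C–H between benzyloxy and methoxy, with the weakly polar medium favouring complex-induced ring lithiation over benzylic deprotonation, and iodine trapping the aryllithium.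

Step 5
Reactants: 7 1-(benzyloxy)-2-iodo-5-methoxy-3,4-bis(methoxymethoxy)benzene
Product: 8 4-(benzyloxy)-3-iodo-6-methoxybenzene-1,2-diol
Conditions: conc. HCl (cat.), MeOH, 45 °C, under Ar; used directly
Reagents that add atoms: none
Why: Acid-catalysed transacetalisation to methanol should remove both methoxymethyl groups while the benzyl ether, methyl ether and aryl iodide are stable to dilute acid.

Step 6
Reactants: 8 4-(benzyloxy)-3-iodo-6-methoxybenzene-1,2-diol; 9 phenylacetylene; 10 carbon monoxide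
Product: 13 5-(benzyloxy)-8-hydroxy-7-methoxy-2-phenyl-4H-chromen-4-one, via aryl ynone 11 (not isolated), via enaminone 12 (not isolated)
Conditions: PdCl2(dppf) (5 mol %), CO (20 bar), Et2NH (degassed, solvent), 120 °C, no copper
Reagents that add atoms: none
Why: Pd(0) inserts into the C–I bond of 8, CO inserts to give an aroyl–palladium species, and amine-assisted transfer of the phenylethynyl group followed by reductive elimination forms C4a–C4 and C4–C3 in ynone 11. Diethylamine then adds to the alkyne carbon that becomes C2 to give enaminone 12, and the hydroxyl ortho to the ketone attacks the same carbon and expels the amine, forming O1–C2 and closing the pyranone ring in a net 6-endo-dig oxa-Michael (addition–elimination) mode. The closest known reaction type is the palladium-catalysed carbonylative Sonogashira coupling–cyclisation of 2-iodophenols with terminal alkynes under CO in a secondary amine, which gives flavones. No stereocentre is formed. Six-membered closure should win over 5-exo-dig aurone closure because the reaction runs through the enaminone; the copper-free, high-pressure CO regime favours acyl transfer over direct alkynylation (which would lead to a benzofuran); and dppf is an electron-rich, wide-bite-angle ligand suited to the di-ortho-substituted, electron-rich iodide. Of the two catechol hydroxyls only the one ortho to the acyl carbon can reach C2, so the other is left as the free 8-hydroxyl.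

Step 7
Reactants: 13 5-(benzyloxy)-8-hydroxy-7-methoxy-2-phenyl-4H-chromen-4-one; 14 butyryl chloride (butanoyl chloride)
Product: 15 5-(benzyloxy)-7-methoxy-4-oxo-2-phenyl-4H-chromen-8-yl butanoate
Conditions: Et3N, DMAP (cat.), CH2Cl2, 0 °C
Reagents that add atoms: none
Why: DMAP-catalysed O-acylation (nucleophilic acyl substitution) at the 8-hydroxyl, the only free hydroxyl in 13.

Step 8
Reactants: 15 5-(benzyloxy)-7-methoxy-4-oxo-2-phenyl-4H-chromen-8-yl butanoate
Product: 17 5-(benzyloxy)-3-hydroxy-7-methoxy-4-oxo-2-phenyl-4H-chromen-8-yl butanoate, via flavone epoxide 16 (not isolated)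
Conditions: DMDO (acetone solution, small excess), CH2Cl2, 0 °C → rt; concentrate; then p-TsOH·H2O (cat.), CH2Cl2, rt
Reagents that add atoms: dimethyldioxirane (DMDO), CC1(C)OO1
Why: Electrophilic epoxidation of the C2=C3 enol-ether alkene under neutral conditions should give the racemic 2,3-epoxide, which on acid catalysis opens at C2 to the O1- and phenyl-stabilised cation and loses H3 to give the 3-hydroxyflavone, so both transient stereocentres are lost and the aryl ester is spared.

Step 9
Reactants: 17 5-(benzyloxy)-3-hydroxy-7-methoxy-4-oxo-2-phenyl-4H-chromen-8-yl butanoate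
Product: 18 3,5-dihydroxy-7-methoxy-4-oxo-2-phenyl-4H-chromen-8-yl butanoate
Conditions: H2 (1 atm), 10% Pd/C, EtOAc, rt
Reagents that add atoms: none
Why: Catalytic hydrogenolysis of the benzyl aryl ether in a non-nucleophilic solvent should leave the aryl butyrate, the tetrasubstituted C2=C3 bond and the methyl ether intact.

**Compound list**

1 | 5-hydroxyvanillin (3,4-dihydroxy-5-methoxybenzaldehyde) | COc1cc(C=O)cc(O)c1O | starting material
2 | 3-methoxy-4,5-bis(methoxymethoxy)benzaldehyde | COCOc1cc(C=O)cc(OC)c1OCOC | intermediate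
3 | 3-methoxy-4,5-bis(methoxymethoxy)phenyl formate | COCOc1cc(OC=O)cc(OC)c1OCOC | intermediate (not isolated)
4 | 3-methoxy-4,5-bis(methoxymethoxy)phenol | COCOc1cc(O)cc(OC)c1OCOC | intermediate
5 | 5-(benzyloxy)-1-methoxy-2,3-bis(methoxymethoxy)benzene | COCOc1cc(OCc2ccccc2)cc(OC)c1OCOC | intermediate
6 | [6-(benzyloxy)-4-methoxy-2,3-bis(methoxymethoxy)phenyl]lithium | [Li]c1c(OCOC)c(OCOC)c(OC)cc1OCc1ccccc1 | intermediate (not isolated)
7 | 1-(benzyloxy)-2-iodo-5-methoxy-3,4-bis(methoxymethoxy)benzene | COCOc1c(I)c(OCc2ccccc2)cc(OC)c1OCOC | intermediate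
8 | 4-(benzyloxy)-3-iodo-6-methoxybenzene-1,2-diol | COc1cc(OCc2ccccc2)c(I)c(O)c1O | intermediate
9 | phenylacetylene | C#Cc1ccccc1 | starting material
10 | carbon monoxide | [C-]#[O+] | starting material
11 | 1-[6-(benzyloxy)-2,3-dihydroxy-4-methoxyphenyl]-3-phenylprop-2-yn-1-one | COc1cc(OCc2ccccc2)c(C(=O)C#Cc2ccccc2)c(O)c1O | intermediate (not isolated)
12 | (E)-1-[6-(benzyloxy)-2,3-dihydroxy-4-methoxyphenyl]-3-(diethylamino)-3-phenylprop-2-en-1-one (alkene geometry of no consequence) | COc1cc(OCc2ccccc2)c(C(=O)/C=C(/N(CC)CC)c2ccccc2)c(O)c1O | intermediate (not isolated)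
13 | 5-(benzyloxy)-8-hydroxy-7-methoxy-2-phenyl-4H-chromen-4-one | COc1cc(OCc2ccccc2)c2c(=O)cc(-c3ccccc3)oc2c1O | intermediate
14 | butyryl chloride | CCCC(=O)Cl | starting material
15 | 5-(benzyloxy)-7-methoxy-4-oxo-2-phenyl-4H-chromen-8-yl butanoate | CCCC(=O)Oc1c(OC)cc(OCc2ccccc2)c2c(=O)cc(-c3ccccc3)oc12 | intermediate
16 | 5-(benzyloxy)-2,3-epoxy-7-methoxy-4-oxo-2-phenyl-2,3-dihydro-4H-chromen-8-yl butanoate (racemic; cis fusion forced by the oxirane) | CCCC(=O)Oc1c(OC)cc(OCc2ccccc2)c2C(=O)C3OC3(c3ccccc3)Oc12 | intermediate (not isolated)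
17 | 5-(benzyloxy)-3-hydroxy-7-methoxy-4-oxo-2-phenyl-4H-chromen-8-yl butanoate | CCCC(=O)Oc1c(OC)cc(OCc2ccccc2)c2c(=O)c(O)c(-c3ccccc3)oc12 | intermediate
18 | 3,5-dihydroxy-7-methoxy-4-oxo-2-phenyl-4H-chromen-8-yl butanoate | CCCC(=O)Oc1c(OC)cc(O)c2c(=O)c(O)c(-c3ccccc3)oc12 | target

**Step count**

Total steps: 9. Longest linear sequence: 9 (from 1 to 18).

**Steps most likely to fail**

1. Step 6 (carbonylative annulation). The aroyl–palladium intermediate may be intercepted by diethylamine (aminocarbonylation). The iodide may be alkynylated without CO uptake and close to a benzofuran. The ynone may close in the 5-exo mode. The iodide may be reduced. The chelating catecholate may deactivate the catalyst.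
Fallback, from 7 back to 13, without palladium: iodine–lithium exchange on 7 (n-BuLi, THF, −78 °C) regenerates aryllithium 6, which is added to 3-phenylprop-2-ynal to give racemic 1-[6-(benzyloxy)-4-methoxy-2,3-bis(methoxymethoxy)phenyl]-3-phenylprop-2-yn-1-ol F1. MnO2 in CH2Cl2 oxidises this to 1-[6-(benzyloxy)-4-methoxy-2,3-bis(methoxymethoxy)phenyl]-3-phenylprop-2-yn-1-one F2. Conjugate addition of diethylamine in EtOH gives (E)-1-[6-(benzyloxy)-4-methoxy-2,3-bis(methoxymethoxy)phenyl]-3-(diethylamino)-3-phenylprop-2-en-1-one F3. HCl in MeOH at 50 °C then removes both acetals and cyclises the liberated enaminone 12 with loss of diethylamine to give 13. Any enaminone hydrolysed to the 1,3-diketone should cyclodehydrate to the same flavone under the acid.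

2. Step 8 (epoxidation–rearrangement). Epoxidation of the electron-poor C2=C3 bond may be slow enough that oxidation of the benzylic CH2 or of the electron-rich ring A competes. The epoxide may also open along other pathways than loss of H3.
Fallback, from 13 back to 18, by C3 metalation–borylation–oxidation carried out before the ester is introduced: 13 is protected (MOMCl, i-Pr2NEt) as 5-(benzyloxy)-7-methoxy-8-(methoxymethoxy)-2-phenyl-4H-chromen-4-one F4. LDA in THF at −78 °C gives [5-(benzyloxy)-7-methoxy-8-(methoxymethoxy)-4-oxo-2-phenyl-4H-chromen-3-yl]lithium F5, and B(OMe)3 traps it as dimethyl [5-(benzyloxy)-7-methoxy-8-(methoxymethoxy)-4-oxo-2-phenyl-4H-chromen-3-yl]boronate F6. H2O2/AcOH oxidises this to 5-(benzyloxy)-3-hydroxy-7-methoxy-8-(methoxymethoxy)-2-phenyl-4H-chromen-4-one F7. Benzylation (BnBr, K2CO3, DMF) gives 3,5-bis(benzyloxy)-7-methoxy-8-(methoxymethoxy)-2-phenyl-4H-chromen-4-one F8. HCl/MeOH frees 3,5-bis(benzyloxy)-8-hydroxy-7-methoxy-2-phenyl-4H-chromen-4-one F9. Acylation with 14 (Et3N, DMAP) gives 3,5-bis(benzyloxy)-7-methoxy-4-oxo-2-phenyl-4H-chromen-8-yl butanoate F10. Hydrogenolysis (H2, Pd/C, EtOAc) of both benzyl ethers gives 18.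

3. Step 4 (ortho-lithiation–iodination). The base may deprotonate the benzylic CH2, followed by [1,2]-Wittig rearrangement. Site selectivity between the two ring C–H positions may also be incomplete.
Fallback, from 2 back to 7, with the metalation done before any benzyl group is present and directed by an in situ α-amino alkoxide together with the adjacent acetal: 2 is treated with lithium N,N,N′-trimethylethylenediamide in THF at −20 °C to give lithium {[2-(dimethylamino)ethyl](methyl)amino}[3-methoxy-4,5-bis(methoxymethoxy)phenyl]methanolate F11. n-BuLi (3 equiv, −20 °C) lithiates the ring position next to the acetal to give the 2-lithio derivative of this alkoxide F12. Iodine at −78 °C gives the corresponding 2-iodo amino alkoxide F13, and aqueous work-up releases 2-iodo-5-methoxy-3,4-bis(methoxymethoxy)benzaldehyde F14. Baeyer–Villiger oxidation (mCPBA, CH2Cl2) gives 2-iodo-5-methoxy-3,4-bis(methoxymethoxy)phenyl formate F15, and methanolysis (K2CO3, MeOH) gives 2-iodo-5-methoxy-3,4-bis(methoxymethoxy)phenol F16. Benzylation (BnBr, K2CO3, DMF) gives 7.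

**Further compounds**

F1 | step 6 | rac-1-[6-(benzyloxy)-4-methoxy-2,3-bis(methoxymethoxy)phenyl]-3-phenylprop-2-yn-1-ol | COCOc1c(C(O)C#Cc2ccccc2)c(OCc2ccccc2)cc(OC)c1OCOC
F2 | step 6 | 1-[6-(benzyloxy)-4-methoxy-2,3-bis(methoxymethoxy)phenyl]-3-phenylprop-2-yn-1-one | COCOc1c(C(=O)C#Cc2ccccc2)c(OCc2ccccc2)cc(OC)c1OCOC
F3 | step 6 | (E)-1-[6-(benzyloxy)-4-methoxy-2,3-bis(methoxymethoxy)phenyl]-3-(diethylamino)-3-phenylprop-2-en-1-one | COCOc1c(C(=O)/C=C(/N(CC)CC)c2ccccc2)c(OCc2ccccc2)cc(OC)c1OCOC
F4 | step 8 | 5-(benzyloxy)-7-methoxy-8-(methoxymethoxy)-2-phenyl-4H-chromen-4-one | COCOc1c(OC)cc(OCc2ccccc2)c2c(=O)cc(-c3ccccc3)oc12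
F5 | step 8 | [5-(benzyloxy)-7-methoxy-8-(methoxymethoxy)-4-oxo-2-phenyl-4H-chromen-3-yl]lithium | COCOc1c(OC)cc(OCc2ccccc2)c2c(=O)c([Li])c(-c3ccccc3)oc12
F6 | step 8 | dimethyl [5-(benzyloxy)-7-methoxy-8-(methoxymethoxy)-4-oxo-2-phenyl-4H-chromen-3-yl]boronate | COCOc1c(OC)cc(OCc2ccccc2)c2c(=O)c(B(OC)OC)c(-c3ccccc3)oc12
F7 | step 8 | 5-(benzyloxy)-3-hydroxy-7-methoxy-8-(methoxymethoxy)-2-phenyl-4H-chromen-4-one | COCOc1c(OC)cc(OCc2ccccc2)c2c(=O)c(O)c(-c3ccccc3)oc12
F8 | step 8 | 3,5-bis(benzyloxy)-7-methoxy-8-(methoxymethoxy)-2-phenyl-4H-chromen-4-one | COCOc1c(OC)cc(OCc2ccccc2)c2c(=O)c(OCc3ccccc3)c(-c3ccccc3)oc12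
F9 | step 8 | 3,5-bis(benzyloxy)-8-hydroxy-7-methoxy-2-phenyl-4H-chromen-4-one | COc1cc(OCc2ccccc2)c2c(=O)c(OCc3ccccc3)c(-c3ccccc3)oc2c1O
F10 | step 8 | 3,5-bis(benzyloxy)-7-methoxy-4-oxo-2-phenyl-4H-chromen-8-yl butanoate | CCCC(=O)Oc1c(OC)cc(OCc2ccccc2)c2c(=O)c(OCc3ccccc3)c(-c3ccccc3)oc12
F11 | step 4 | lithium {[2-(dimethylamino)ethyl](methyl)amino}[3-methoxy-4,5-bis(methoxymethoxy)phenyl]methanolate | [Li]OC(N(C)CCN(C)C)c1cc(OC)c(OCOC)c(OCOC)c1
F12 | step 4 | lithium {[2-(dimethylamino)ethyl](methyl)amino}[2-lithio-5-methoxy-3,4-bis(methoxymethoxy)phenyl]methanolate | [Li]OC(N(C)CCN(C)C)c1cc(OC)c(OCOC)c(OCOC)c1[Li]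
F13 | step 4 | lithium {[2-(dimethylamino)ethyl](methyl)amino}[2-iodo-5-methoxy-3,4-bis(methoxymethoxy)phenyl]methanolate | [Li]OC(N(C)CCN(C)C)c1cc(OC)c(OCOC)c(OCOC)c1I
F14 | step 4 | 2-iodo-5-methoxy-3,4-bis(methoxymethoxy)benzaldehyde | COCOc1c(I)c(C=O)cc(OC)c1OCOC
F15 | step 4 | 2-iodo-5-methoxy-3,4-bis(methoxymethoxy)phenyl formate | COCOc1c(I)c(OC=O)cc(OC)c1OCOC
F16 | step 4 | 2-iodo-5-methoxy-3,4-bis(methoxymethoxy)phenol | COCOc1c(I)c(O)cc(OC)c1OCOC
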